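## Retrosynthetic overview

1. The last bond is the diene C–C bond of the hydroxy-ketone arm: Stille union of a lactone-borne (E)-2-bromopropenyl group with an (E)-vinylstannane that already carries the syn-aldol methyl ketone (Evans aldol, Weinreb amide, MeMgBr).
2. The bromopropenyl group is put on C3 by α-alkenylation of the zinc enolate of the trans-4,5-disubstituted butyrolactone with (E)-2-bromo-1-iodopropene (C3 set trans to the C4 methyl).
3. Key disconnection: the lactone acyl C–O bond. The only ring is closed by oxygenative lactonisation of a terminal alkyne onto its own homopropargylic hydroxyl.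
4. The homopropargylic alcohol comes from anti-selective addition of the allenylindium reagent made from (R)-but-3-yn-2-yl mesylate to the (2E,4E,6R)-dienal (this sets C4 and C5 of the lactone).
5. The dienal comes from (E)-hept-2-en-1-ol by bromination, copper-catalysed asymmetric allylic methylation, cross-metathesis with crotonaldehyde and Wittig homologation.

Assumption: in step 2 the (R,R)-Taniaphos ligand is taken to give the (R)-alkene, by analogy with the cinnamyl series; if the measured rotation shows the opposite sense, the mirror-image ligand is used.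

## Route

Step 1
Reactants: 1 (E)-hept-2-en-1-ol
Product: 2 (E)-1-bromohept-2-ene
Conditions: PBr3 (0.4 equiv), Et2O, −10 °C
Reagents that add atoms: phosphorus tribromide, BrP(Br)Br
Why: Primary allylic alcohol to bromide by SN2 displacement of the phosphite ester; the E alkene is kept and no stereocentre is involved.

Step 2
Reactants: 2 (E)-1-bromohept-2-ene
Product: 3 (R)-3-methylhept-1-ene
Conditions: MeMgBr (1.15 equiv), CuBr·SMe2 (1 mol%), (R,R)-Taniaphos [(RP)-1-[(R)-(dimethylamino)(2-diphenylphosphanylphenyl)methyl]-2-(diphenylphosphanyl)ferrocene] (1.1 mol%), CH2Cl2, −75 °C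
Reagents that add atoms: methylmagnesium bromide, C[Mg]Br
Why: Copper-catalysed asymmetric allylic alkylation (SN2′) in which the chiral diphosphine–methylcopper complex delivers methyl to C3 anti to bromide with high branched selectivity, setting the (R) methyl stereocentre.

Step 3
Reactants: 3 (R)-3-methylhept-1-ene and 4 (E)-but-2-enal (crotonaldehyde)
Product: 5 (2E,4R)-4-methyloct-2-enal
Conditions: 4 (4 equiv), second-generation Hoveyda–Grubbs catalyst [RuCl2(H2IMes)(=CH-C6H4-2-O-i-Pr)] (3 mol%), CH2Cl2, 40 °C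
Reagents that add atoms: none
Why: Olefin cross-metathesis of a terminal alkene with an enal gives the (E)-enal with loss of propene and does not touch the allylic stereocentre.

Step 4
Reactants: 5 (2E,4R)-4-methyloct-2-enal and 6 2-(triphenyl-λ5-phosphanylidene)propanal
Product: 7 (2E,4E,6R)-2,6-dimethyldeca-2,4-dienal
Conditions: toluene, 90 °C
Reagents that add atoms: none
Why: Wittig olefination with a stabilised ylide gives the (E)-trisubstituted enal, and the more hindered, more conjugated product aldehyde does not react further.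

Step 5
Reactants: 8 (R)-but-3-yn-2-ol
Product: 9 (R)-but-3-yn-2-yl methanesulfonate
Conditions: MsCl, Et3N, CH2Cl2, −78 → 0 °C
Reagents that add atoms: methanesulfonyl chloride, CS(=O)(=O)Cl
Why: O-sulfonylation; the stereocentre is not involved.

Step 6
Reactants: 7 (2E,4E,6R)-2,6-dimethyldeca-2,4-dienal and 9 (R)-but-3-yn-2-yl methanesulfonate
Product: 11 (3S,4S,5E,7E,9R)-3,5,9-trimethyltrideca-5,7-dien-1-yn-4-ol, via allenylindium reagent 10 (not isolated)
Conditions: PdCl2(dppf) (5 mol%), InI (1.5 equiv), THF–HMPA 3:1, rt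
Reagents that add atoms: none
Why: Marshall propargylation, in which zerovalent palladium opens the mesylate anti (SN2′), the allenylpalladium transmetalates to the allenylindium, and a cyclic SE2′ addition to the aldehyde gives the anti adduct; C3 is fixed by the mesylate (net inversion) and C4 by the anti transition state.

Step 7
Reactants: 11 (3S,4S,5E,7E,9R)-3,5,9-trimethyltrideca-5,7-dien-1-yn-4-ol
Product: 13 (4S,5S)-4-methyl-5-[(2E,4E,6R)-6-methyldeca-2,4-dien-2-yl]oxolan-2-one, via hydroxy ketene 12 (not isolated)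
Conditions: [Rh(cod)Cl]2 (2.5 mol%), P(4-FC6H4)3 (10 mol%), 4-picoline N-oxide (1.5 equiv), MeCN, 60 °C
Reagents that add atoms: 4-picoline N-oxide, Cc1cc[n+]([O-])cc1
Why: Proposed new method: monovalent rhodium converts the terminal alkyne into a Rh=C=CH vinylidene, the N-oxide transfers oxygen to the electrophilic vinylidene carbon to give a rhodium-bound ketene, and the neighbouring C4 hydroxyl adds to it to close the five-membered lactone C–O bond (if the hydroxyl adds first, the resulting cyclic oxacarbene is oxidised to the same lactone), under near-neutral conditions that should leave the diene and the C4/C5 stereocentres alone; the closest known reactions are the ruthenium-vinylidene cycloisomerisation–oxidation of homopropargylic alcohols to butyrolactones and the rhodium-catalysed oxygenative ester formation from terminal alkynes and external alcohols, neither shown on an allylic, diene-bearing homopropargylic alcohol.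

Step 8
Reactants: 14 propyne
Product: 15 (E)-2-bromo-1-iodoprop-1-ene
Conditions: IBr, CH2Cl2, −78 °C
Reagents that add atoms: iodine monobromide, IBr
Why: Electrophilic anti addition of I–Br to the alkyne, iodine to the terminal carbon and bromide to the internal one, gives the (E)-dihalide.

Step 9
Reactants: 13 (4S,5S)-4-methyl-5-[(2E,4E,6R)-6-methyldeca-2,4-dien-2-yl]oxolan-2-one and 15 (E)-2-bromo-1-iodoprop-1-ene
Product: 18 (3R,4S,5S)-3-[(E)-2-bromoprop-1-en-1-yl]-4-methyl-5-[(2E,4E,6R)-6-methyldeca-2,4-dien-2-yl]oxolan-2-one, via lithium enolate 16 (not isolated), via chlorozinc enolate 17 (not isolated)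
Conditions: LiN(SiMe3)2, THF, −78 °C; ZnCl2, −78 → 0 °C; 15, Pd(P(t-Bu)3)2 (5 mol%), rt
Reagents that add atoms: none
Why: Palladium-catalysed α-alkenylation of a zinc ester enolate (Reformatsky/Negishi-type enolate cross-coupling), in which zerovalent palladium inserts into C–I far faster than C–Br, the alkene geometry is retained, and the new C3 bond forms on the enolate face opposite the C4 methyl (also the thermodynamic trans isomer).

Step 10
Reactants: 19 prop-2-yn-1-ol
Product: 20 (E)-3-(tributylstannyl)prop-2-en-1-ol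
Conditions: Bu3SnH, AIBN (cat.), neat, 80 °C; chromatography
Reagents that add atoms: tributyltin hydride, CCCC[SnH](CCCC)CCCC
Why: Radical hydrostannation puts tin on the terminal carbon and gives mainly the (E)-isomer, which is separated from the minor isomers.

Step 11
Reactants: 20 (E)-3-(tributylstannyl)prop-2-en-1-ol
Product: 21 (E)-3-(tributylstannyl)prop-2-enal
Conditions: MnO2, CH2Cl2, rt
Reagents that add atoms: none
Why: Selective allylic alcohol oxidation; the vinylstannane and the E geometry survive.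

Step 12
Reactants: 21 (E)-3-(tributylstannyl)prop-2-enal and 22 (R)-4-benzyl-3-propanoyl-1,3-oxazolidin-2-one
Product: 24 (R)-4-benzyl-3-[(2R,3R,4E)-3-hydroxy-2-methyl-5-(tributylstannyl)pent-4-enoyl]-1,3-oxazolidin-2-one, via boron enolate 23 (not isolated)
Conditions: Bu2BOTf, Et3N, CH2Cl2, 0 °C; 21, −78 → 0 °C; pH 7 buffer, MeOH, H2O2, 0 °C
Reagents that add atoms: none
Why: Evans syn-aldol through the (Z)-dibutylboron enolate and a Zimmerman–Traxler chair, in which the (R)-benzyl auxiliary fixes both new stereocentres (syn, 2R,3R).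

Step 13
Reactants: 24 (R)-4-benzyl-3-[(2R,3R,4E)-3-hydroxy-2-methyl-5-(tributylstannyl)pent-4-enoyl]-1,3-oxazolidin-2-one
Product: 25 (2R,3R,4E)-3-hydroxy-N-methoxy-N,2-dimethyl-5-(tributylstannyl)pent-4-enamide
Conditions: MeNH(OMe)·HCl, AlMe3, THF, −20 → 0 °C
Reagents that add atoms: N,O-dimethylhydroxylamine hydrochloride, CNOC.Cl
Why: Hydroxyl-assisted aluminium amide transamidation of the imide (Weinreb amide formation) releases the auxiliary without epimerisation.

Step 14
Reactants: 25 (2R,3R,4E)-3-hydroxy-N-methoxy-N,2-dimethyl-5-(tributylstannyl)pent-4-enamide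
Product: 26 (3R,4R,5E)-4-hydroxy-3-methyl-6-(tributylstannyl)hex-5-en-2-one
Conditions: MeMgBr (3 equiv), THF, −78 → 0 °C
Reagents that add atoms: methylmagnesium bromide, C[Mg]Br
Why: Weinreb ketone synthesis, where the chelated tetrahedral intermediate stops the addition at the methyl ketone and the alkoxide formed first protects against retro-aldol.

Step 15
Reactants: 18 (3R,4S,5S)-3-[(E)-2-bromoprop-1-en-1-yl]-4-methyl-5-[(2E,4E,6R)-6-methyldeca-2,4-dien-2-yl]oxolan-2-one and 26 (3R,4R,5E)-4-hydroxy-3-methyl-6-(tributylstannyl)hex-5-en-2-one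
Product: 27 (3S,4S,5S)-3-[(1E,3E,5S,6R)-5-hydroxy-2,6-dimethyl-7-oxoocta-1,3-dien-1-yl]-4-methyl-5-[(2E,4E,6R)-6-methyldeca-2,4-dien-2-yl]oxolan-2-one
Conditions: Pd2(dba)3 (5 mol%), AsPh3 (20 mol%), CuI (10 mol%), degassed NMP, 45 °C
Reagents that add atoms: none
Why: Stille cross-coupling with retention at both alkenes gives the (E,E)-diene under neutral conditions that spare the β-hydroxy ketone and the epimerisable C3; the changed descriptors at C3 and C5′ reflect only the loss of Br and Sn from the priority order.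

## Compound list

1 | (E)-hept-2-en-1-ol | CCCC/C=C/CO | starting material
2 | (E)-1-bromohept-2-ene | CCCC/C=C/CBr | intermediate
3 | (R)-3-methylhept-1-ene | CCCC[C@@H](C)C=C | intermediate
4 | (E)-but-2-enal | C/C=C/C=O | starting material
5 | (2E,4R)-4-methyloct-2-enal | CCCC[C@@H](C)/C=C/C=O | intermediate
6 | 2-(triphenyl-λ5-phosphanylidene)propanal | CC(C=O)=P(c1ccccc1)(c1ccccc1)c1ccccc1 | starting material
7 | (2E,4E,6R)-2,6-dimethyldeca-2,4-dienal | CCCC[C@@H](C)/C=C/C=C(\C)C=O | intermediate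
8 | (R)-but-3-yn-2-ol | C#C[C@@H](C)O | starting material
9 | (R)-but-3-yn-2-yl methanesulfonate | C#C[C@@H](C)OS(C)(=O)=O | intermediate
10 | (P)-buta-1,2-dien-1-yl(iodo)indium methanesulfonate (allenylindium reagent) | C[C]([H])=[C@@]=[C]([H])[In](I)OS(C)(=O)=O | intermediate
11 | (3S,4S,5E,7E,9R)-3,5,9-trimethyltrideca-5,7-dien-1-yn-4-ol | CCCC[C@@H](C)/C=C/C=C(\C)[C@@H](O)[C@@H](C)C#C | intermediate
12 | (3S,4S,5E,7E,9R)-4-hydroxy-3,5,9-trimethyltrideca-1,5,7-trien-1-one (hydroxy ketene) | CCCC[C@@H](C)/C=C/C=C(\C)[C@@H](O)[C@@H](C)C=C=O | intermediate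
13 | (4S,5S)-4-methyl-5-[(2E,4E,6R)-6-methyldeca-2,4-dien-2-yl]oxolan-2-one | CCCC[C@@H](C)/C=C/C=C(\C)[C@H]1OC(=O)C[C@@H]1C | intermediate
14 | propyne | CC#C | starting material
15 | (E)-2-bromo-1-iodoprop-1-ene | I/C=C(/Br)C | intermediate
16 | lithium (4S,5S)-4-methyl-5-[(2E,4E,6R)-6-methyldeca-2,4-dien-2-yl]-4,5-dihydrofuran-2-olate (lithium enolate) | CCCC[C@@H](C)/C=C/C=C(\C)[C@H]1OC(O[Li])=C[C@@H]1C | intermediate
17 | chlorozinc (4S,5S)-4-methyl-5-[(2E,4E,6R)-6-methyldeca-2,4-dien-2-yl]-4,5-dihydrofuran-2-olate (chlorozinc enolate) | CCCC[C@@H](C)/C=C/C=C(\C)[C@H]1OC(O[Zn]Cl)=C[C@@H]1C | intermediate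
18 | (3R,4S,5S)-3-[(E)-2-bromoprop-1-en-1-yl]-4-methyl-5-[(2E,4E,6R)-6-methyldeca-2,4-dien-2-yl]oxolan-2-one | CCCC[C@@H](C)/C=C/C=C(\C)[C@H]1OC(=O)[C@@H](/C=C(C)/Br)[C@@H]1C | intermediate
19 | prop-2-yn-1-ol | C#CCO | starting material
20 | (E)-3-(tributylstannyl)prop-2-en-1-ol | CCCC[Sn](CCCC)(CCCC)/C=C/CO | intermediate
21 | (E)-3-(tributylstannyl)prop-2-enal | CCCC[Sn](CCCC)(CCCC)/C=C/C=O | intermediate
22 | (R)-4-benzyl-3-propanoyl-1,3-oxazolidin-2-one | CCC(=O)N1[C@H](Cc2ccccc2)COC1=O | starting material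
23 | (Z)-dibutylboron enolate of 22, (R)-4-benzyl-3-[(Z)-1-(dibutylboranyloxy)prop-1-en-1-yl]-1,3-oxazolidin-2-one | C/C=C(\OB(CCCC)CCCC)N1[C@H](Cc2ccccc2)COC1=O | intermediate
24 | (R)-4-benzyl-3-[(2R,3R,4E)-3-hydroxy-2-methyl-5-(tributylstannyl)pent-4-enoyl]-1,3-oxazolidin-2-one | CCCC[Sn](CCCC)(CCCC)/C=C/[C@H](O)[C@@H](C)C(=O)N1[C@H](Cc2ccccc2)COC1=O | intermediate
25 | (2R,3R,4E)-3-hydroxy-N-methoxy-N,2-dimethyl-5-(tributylstannyl)pent-4-enamide | CCCC[Sn](CCCC)(CCCC)/C=C/[C@H](O)[C@@H](C)C(=O)N(C)OC | intermediate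
26 | (3R,4R,5E)-4-hydroxy-3-methyl-6-(tributylstannyl)hex-5-en-2-one | CCCC[Sn](CCCC)(CCCC)/C=C/[C@H](O)[C@@H](C)C(C)=O | intermediate
27 | (3S,4S,5S)-3-[(1E,3E,5S,6R)-5-hydroxy-2,6-dimethyl-7-oxoocta-1,3-dien-1-yl]-4-methyl-5-[(2E,4E,6R)-6-methyldeca-2,4-dien-2-yl]oxolan-2-one | CCCC[C@@H](C)/C=C/C=C(\C)[C@H]1OC(=O)[C@@H](/C=C(C)/C=C/[C@H](O)[C@@H](C)C(C)=O)[C@@H]1C | target

## Step count and risks

Total step count: 15. Longest linear sequence: 8 steps (steps 1, 2, 3, 4, 6, 7, 9, 15).

Three steps most likely to fail: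

Step 7 (the proposed new lactonisation). The rhodium vinylidene may be slowed by diene binding, the alcohol may add and give the 2,3-dihydrofuran without oxidation, or the N-oxide may attack elsewhere. The fallback uses known chemistry, sets out from 11 and returns at 13. Compound 11 is treated with freshly made dicyclohexylborane (2.2 equiv, THF, 0 °C); the first equivalent caps the hydroxyl and the second hydroborates the terminal alkyne anti-Markovnikov to give dicyclohexyl[(1E,3S,4S,5E,7E,9R)-4-(dicyclohexylboranyloxy)-3,5,9-trimethyltrideca-1,5,7-trien-1-yl]borane F1. Oxidation in the same flask with NaBO3·4H2O gives the aldehyde, which closes to the lactol (4S,5S)-4-methyl-5-[(2E,4E,6R)-6-methyldeca-2,4-dien-2-yl]oxolan-2-ol F2. TEMPO with PhI(OAc)2 in CH2Cl2 then oxidises the lactol to 13.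

Step 9 (α-alkenylation). Zerovalent palladium could ionise the allylic C5–O bond of the lactone, the product could be alkenylated twice, or the new alkene could move into conjugation. The fallback sets out from 13 and returns at 18, replacing the nucleophilic enolate coupling by a radical cross-electrophile coupling. The lithium enolate 16 is trapped with Me3SiCl as trimethyl{[(4S,5S)-4-methyl-5-[(2E,4E,6R)-6-methyldeca-2,4-dien-2-yl]-4,5-dihydrofuran-2-yl]oxy}silane F3. NBS at −78 °C converts this into (4R,5S)-3-bromo-4-methyl-5-[(2E,4E,6R)-6-methyldeca-2,4-dien-2-yl]oxolan-2-one F4 (either C3 epimer serves). Nickel-catalysed reductive coupling of F4 with 15 (NiBr2(dme), 4,4′-di-tert-butyl-2,2′-bipyridine, Mn powder, DMA, rt) gives 18, the α-radical being captured trans to the C4 methyl.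

Step 15 (Stille coupling). Oxidative addition into the hindered 2-bromoalkene may be slow, and the stannane may protodestannylate or homocouple. The fallback sets out from 18 and returns at 27, moving the aldol to the end. Compound 18 is coupled under the same palladium conditions with the simpler stannane 21 to give (2E,4E)-4-methyl-5-[(3S,4S,5S)-4-methyl-5-[(2E,4E,6R)-6-methyldeca-2,4-dien-2-yl]-2-oxooxolan-3-yl]penta-2,4-dienal F5. A syn-selective Mukaiyama aldol of F5 with (Z)-2-(trimethylsilyloxy)but-2-ene, catalysed by the B-butyl oxazaborolidinone of N-tosyltryptophan (the enantiomer that gives the 5S,6R product; EtCN, −78 °C), gives (3S,4S,5S)-3-[(1E,3E,5S,6R)-2,6-dimethyl-7-oxo-5-(trimethylsilyloxy)octa-1,3-dien-1-yl]-4-methyl-5-[(2E,4E,6R)-6-methyldeca-2,4-dien-2-yl]oxolan-2-one F6. Dilute HCl on work-up removes the silyl group and gives 27.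

## Further compounds

F1 | step 7 | dicyclohexyl[(1E,3S,4S,5E,7E,9R)-4-(dicyclohexylboranyloxy)-3,5,9-trimethyltrideca-1,5,7-trien-1-yl]borane | CCCC[C@@H](C)/C=C/C=C(\C)[C@@H](OB(C1CCCCC1)C1CCCCC1)[C@@H](C)/C=C/B(C1CCCCC1)C1CCCCC1
F2 | step 7 | (4S,5S)-4-methyl-5-[(2E,4E,6R)-6-methyldeca-2,4-dien-2-yl]oxolan-2-ol (anomer mixture) | CCCC[C@@H](C)/C=C/C=C(\C)[C@H]1OC(O)C[C@@H]1C
F3 | step 9 | trimethyl{[(4S,5S)-4-methyl-5-[(2E,4E,6R)-6-methyldeca-2,4-dien-2-yl]-4,5-dihydrofuran-2-yl]oxy}silane | CCCC[C@@H](C)/C=C/C=C(\C)[C@H]1OC(O[Si](C)(C)C)=C[C@@H]1C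
F4 | step 9 | (4R,5S)-3-bromo-4-methyl-5-[(2E,4E,6R)-6-methyldeca-2,4-dien-2-yl]oxolan-2-one (C3 epimers) | CCCC[C@@H](C)/C=C/C=C(\C)[C@H]1OC(=O)C(Br)[C@@H]1C
F5 | step 15 | (2E,4E)-4-methyl-5-[(3S,4S,5S)-4-methyl-5-[(2E,4E,6R)-6-methyldeca-2,4-dien-2-yl]-2-oxooxolan-3-yl]penta-2,4-dienal | CCCC[C@@H](C)/C=C/C=C(\C)[C@H]1OC(=O)[C@@H](/C=C(C)/C=C/C=O)[C@@H]1C
F6 | step 15 | (3S,4S,5S)-3-[(1E,3E,5S,6R)-2,6-dimethyl-7-oxo-5-(trimethylsilyloxy)octa-1,3-dien-1-yl]-4-methyl-5-[(2E,4E,6R)-6-methyldeca-2,4-dien-2-yl]oxolan-2-one | CCCC[C@@H](C)/C=C/C=C(\C)[C@H]1OC(=O)[C@@H](/C=C(C)/C=C/[C@H](O[Si](C)(C)C)[C@@H](C)C(C)=O)[C@@H]1C
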